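Neolignan numbering is used: C7 benzylic carbinol, C8 aryloxy-bearing carbon, C9 acetoxymethyl carbon. The route rests on replacing the C7–O bond by a C7–Si bond held in a 1,2-oxasilolane (O9, Si, C7, C8, C9). The feature exploited is the 1,3-relation of the C7 and C9 oxygens across C8: a silicon hydride carried on O9 can reach C7 of a C7=C8 aryl enol ether. One Rh-catalysed intramolecular hydrosilylation forms Si–C7, closes the five-membered ring and sets C7 and C8 by syn addition. The precursor is the E 2-aryloxy-3-arylallyl dimethylsilyl ether (aryl cis to CH2O), allyl side chain already in place.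

Key step: step 6

Remark: the sense of induction of Rh–BINAP on this alkene class cannot be predicted; (S)-BINAP is written on the assumption that it gives the (3R,4R) ring, and the antipodal ligand is used if the opposite sense is found.
Design note: the allyl group is carried unprotected, because masking it would add steps after the key step. The silyl ether is made salt-free from the disilazane, so that no chloride or ammonium salt reaches the cationic rhodium catalyst.

Step 1
Reactants: 1 ethyl 2-(diphenoxyphosphoryl)acetate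
Product: 2 ethyl 2-diazo-2-(diphenoxyphosphoryl)acetate
Conditions: p-ABSA, DBU, MeCN, 0 °C → rt
Reagents that add atoms: 4-acetamidobenzenesulfonyl azide (p-ABSA), CC(=O)Nc1ccc(cc1)S(=O)(=O)N=[N+]=[N-]
Why: Regitz diazo transfer, in which the amidine deprotonates the doubly activated methylene, the carbanion attacks the terminal azide nitrogen and the triazene collapses to the diazo compound and the sulfonamide, the aryl phosphonate esters being stable to the non-nucleophilic base.

Step 2
Reactants: 2 ethyl 2-diazo-2-(diphenoxyphosphoryl)acetate; 3 4-allyl-2,6-dimethoxyphenol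
Product: 4 ethyl 2-(4-allyl-2,6-dimethoxyphenoxy)-2-(diphenoxyphosphoryl)acetate (racemic)
Conditions: Rh2(OAc)4 (1 mol %), PhMe, 80 °C, slow addition of 2
Reagents that add atoms: none
Why: Rh(II)-carbenoid O–H insertion, in which the electrophilic acceptor/acceptor carbenoid is captured by the phenolic oxygen (oxonium ylide, then proton shift) faster than it cyclopropanates a remote monosubstituted alkene; the new stereocentre is racemic and is destroyed in step 3.

Step 3
Reactants: 4 ethyl 2-(4-allyl-2,6-dimethoxyphenoxy)-2-(diphenoxyphosphoryl)acetate; 5 3,4,5-trimethoxybenzaldehyde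
Product: 6 ethyl (E)-2-(4-allyl-2,6-dimethoxyphenoxy)-3-(3,4,5-trimethoxyphenyl)prop-2-enoate
Conditions: NaH, THF, 0 °C; then 5, −78 → 0 °C
Reagents that add atoms: none
Why: Horner–Wadsworth–Emmons olefination in its Ando (diaryl phosphonate) variant, where fast irreversible collapse of the kinetic adduct should place the aldehyde aryl cis to the ester, which is the E enol ether because aryloxy outranks the ester; any Z isomer is removed by chromatography, since it would lead to the erythro series.

Step 4
Reactants: 6 ethyl (E)-2-(4-allyl-2,6-dimethoxyphenoxy)-3-(3,4,5-trimethoxyphenyl)prop-2-enoate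
Product: 8 (E)-2-(4-allyl-2,6-dimethoxyphenoxy)-3-(3,4,5-trimethoxyphenyl)prop-2-en-1-ol, via (E)-2-aryloxy-3-arylprop-2-enal 7 (not isolated)
Conditions: DIBAL-H (2.5 equiv), CH2Cl2, −78 → −20 °C; aq. Rochelle salt
Reagents that add atoms: none
Why: DIBAL-H 1,2-reduction of the conjugated ester through the enal to the allylic alcohol should leave the enol ether, its geometry and the allyl group untouched, and the neutral tartrate work-up avoids acid hydrolysis of the enol ether.

Step 5
Reactants: 8 (E)-2-(4-allyl-2,6-dimethoxyphenoxy)-3-(3,4,5-trimethoxyphenyl)prop-2-en-1-ol; 9 1,1,3,3-tetramethyldisilazane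
Product: 10 (E)-[2-(4-allyl-2,6-dimethoxyphenoxy)-3-(3,4,5-trimethoxyphenyl)prop-2-enyloxy]dimethylsilane
Conditions: (HMe2Si)2NH (1.0 equiv), PhMe, 50 °C; volatiles removed in vacuo, filtration under Ar
Reagents that add atoms: none
Why: O-silylation of the primary alcohol by the disilazane gives the hydrosilyl ether with ammonia as the only by-product, so the moisture-sensitive precursor is obtained free of salts and is used at once.

Step 6
Reactants: 10 (E)-[2-(4-allyl-2,6-dimethoxyphenoxy)-3-(3,4,5-trimethoxyphenyl)prop-2-enyloxy]dimethylsilane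
Product: 11 (3R,4R)-4-(4-allyl-2,6-dimethoxyphenoxy)-2,2-dimethyl-3-(3,4,5-trimethoxyphenyl)-1,2-oxasilolane (cis)
Conditions: [Rh((S)-BINAP)(acetone)2]BF4 (3 mol %, from [Rh(nbd)((S)-BINAP)]BF4/H2, then Ar purge), acetone, 0.02 M, 25 °C
Reagents that add atoms: none
Why: Proposed new method: the tethered Si–H adds oxidatively to the cationic Rh(I)–BINAP centre, the C7=C8 bond coordinates, silicon migrates to C7 (the pathway favoured for cationic Rh–diphosphine catalysts, which leaves Rh on C8, α and not β to the aryloxy oxygen) and C8–H reductive elimination completes a suprafacial addition. The closest known reactions are the Rh(I)–chiral diphosphine cyclisation of 3-aryl allyl hydrosilyl ethers and the Pt(0)-catalysed cyclisation of 2-alkoxy allyl hydrosilyl ethers, both followed by C–Si oxidation to 1,3-diols; a trisubstituted alkene carrying both the 2-aryloxy and the 3-aryl group has not been cyclised enantioselectively. The 1,2-oxasilolane closes in the 5-endo-trig mode through the new Si–C7 bond, the only closure the three-atom Si–O9–C9 tether allows without a four-membered ring. C7 is set by the chiral diphosphine, which selects the alkene face that receives silicon, and C8 is set relative to C7 by delivery of hydrogen from the same metal to the same face of the geometrically pure E alkene, which places aryloxy and aryl cis on the ring (threo after oxidation). The step needs face selectivity (ligand), regioselectivity (tether length) and chemoselectivity over the terminal allyl group, the last secured by intramolecularity, 0.02 M dilution, complete removal of H2 after catalyst activation and a salt-free substrate.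

Step 7
Reactants: 11 (3R,4R)-4-(4-allyl-2,6-dimethoxyphenoxy)-2,2-dimethyl-3-(3,4,5-trimethoxyphenyl)-1,2-oxasilolane
Product: 13 (1R,2R)-2-(4-allyl-2,6-dimethoxyphenoxy)-1-(3,4,5-trimethoxyphenyl)propane-1,3-diol, via cyclic 1,3,2-dioxasilinane 12 (not isolated)
Conditions: 30% H2O2, KF, KHCO3, THF/MeOH (1:1), 25 °C
Reagents that add atoms: hydrogen peroxide, OO
Why: Tamao oxidation, in which hydroperoxide adds to the activated alkoxysilane and C7 migrates from silicon to oxygen with retention, the cyclic silyl ether then being hydrolysed in the flask; five-ring β-alkoxy silanes are known to oxidise without β-elimination, basic H2O2 without a nitrile should not epoxidise the allyl group, and no stereocentre is altered.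

Step 8
Reactants: 13 (1R,2R)-2-(4-allyl-2,6-dimethoxyphenoxy)-1-(3,4,5-trimethoxyphenyl)propane-1,3-diol
Product: 14 (2R,3R)-2-(4-allyl-2,6-dimethoxyphenoxy)-3-hydroxy-3-(3,4,5-trimethoxyphenyl)propyl acetate (CNP0079124.1)
Conditions: AcCl (1.1 equiv), 2,4,6-collidine, CH2Cl2, −78 °C
Reagents that add atoms: acetyl chloride, CC(Cl)=O
Why: Low-temperature acyl chloride/collidine acetylation should select the unhindered primary C9 hydroxyl over the secondary benzylic C7 hydroxyl flanked by the aryloxy group, and the stereocentres are not involved.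

Compound list
1 | ethyl 2-(diphenoxyphosphoryl)acetate | CCOC(=O)CP(=O)(Oc1ccccc1)Oc1ccccc1 | starting material
2 | ethyl 2-diazo-2-(diphenoxyphosphoryl)acetate | CCOC(=O)C(=[N+]=[N-])P(=O)(Oc1ccccc1)Oc1ccccc1 | intermediate
3 | 4-allyl-2,6-dimethoxyphenol | C=CCc1cc(OC)c(O)c(OC)c1 | starting material
4 | ethyl 2-(4-allyl-2,6-dimethoxyphenoxy)-2-(diphenoxyphosphoryl)acetate (racemic) | C=CCc1cc(OC)c(OC(C(=O)OCC)P(=O)(Oc2ccccc2)Oc2ccccc2)c(OC)c1 | intermediate
5 | 3,4,5-trimethoxybenzaldehyde | COc1cc(C=O)cc(OC)c1OC | starting material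
6 | ethyl (E)-2-(4-allyl-2,6-dimethoxyphenoxy)-3-(3,4,5-trimethoxyphenyl)prop-2-enoate | C=CCc1cc(OC)c(O/C(C(=O)OCC)=C/c2cc(OC)c(OC)c(OC)c2)c(OC)c1 | intermediate
7 | (E)-2-(4-allyl-2,6-dimethoxyphenoxy)-3-(3,4,5-trimethoxyphenyl)prop-2-enal (not isolated) | C=CCc1cc(OC)c(O/C(C=O)=C/c2cc(OC)c(OC)c(OC)c2)c(OC)c1 | intermediate
8 | (E)-2-(4-allyl-2,6-dimethoxyphenoxy)-3-(3,4,5-trimethoxyphenyl)prop-2-en-1-ol | C=CCc1cc(OC)c(O/C(CO)=C/c2cc(OC)c(OC)c(OC)c2)c(OC)c1 | intermediate
9 | 1,1,3,3-tetramethyldisilazane | C[SiH](C)N[SiH](C)C | starting material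
10 | (E)-[2-(4-allyl-2,6-dimethoxyphenoxy)-3-(3,4,5-trimethoxyphenyl)prop-2-enyloxy]dimethylsilane | C=CCc1cc(OC)c(O/C(CO[SiH](C)C)=C/c2cc(OC)c(OC)c(OC)c2)c(OC)c1 | intermediate
11 | (3R,4R)-4-(4-allyl-2,6-dimethoxyphenoxy)-2,2-dimethyl-3-(3,4,5-trimethoxyphenyl)-1,2-oxasilolane | C=CCc1cc(OC)c(O[C@H](CO[Si]2(C)C)[C@H]2c3cc(OC)c(OC)c(OC)c3)c(OC)c1 | intermediate
12 | (4R,5R)-5-(4-allyl-2,6-dimethoxyphenoxy)-2,2-dimethyl-4-(3,4,5-trimethoxyphenyl)-1,3,2-dioxasilinane (not isolated) | C=CCc1cc(OC)c(O[C@H](CO[Si]2(C)C)[C@H](O2)c3cc(OC)c(OC)c(OC)c3)c(OC)c1 | intermediate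
13 | (1R,2R)-2-(4-allyl-2,6-dimethoxyphenoxy)-1-(3,4,5-trimethoxyphenyl)propane-1,3-diol | C=CCc1cc(OC)c(O[C@H](CO)[C@H](O)c2cc(OC)c(OC)c(OC)c2)c(OC)c1 | intermediate
14 | (2R,3R)-2-(4-allyl-2,6-dimethoxyphenoxy)-3-hydroxy-3-(3,4,5-trimethoxyphenyl)propyl acetate | C=CCc1cc(OC)c(O[C@H](COC(C)=O)[C@H](O)c2cc(OC)c(OC)c(OC)c2)c(OC)c1 | target

Total step count: 8
Longest linear sequence: 8 steps (1 → 14)

Steps most likely to fail

1. Step 6. The Rh–H/Rh–Si species may isomerise or hydrosilylate the terminal allyl group of another molecule before the slower 5-endo closure onto the electron-rich trisubstituted alkene, or the closure may occur with poor face discrimination. The fallback uses no silicon and sets both centres by an Evans syn-selective glycolate aldol; it sets out from 3 and comes back at 13. Phenol 3 is O-alkylated with bromoacetic acid (NaOH, H2O, 80 °C) to 2-(4-allyl-2,6-dimethoxyphenoxy)acetic acid F1. This is activated with PivCl/Et3N (THF, −20 °C) as 2-(4-allyl-2,6-dimethoxyphenoxy)acetic pivalic anhydride F2 (not isolated) and N-acylates (S)-4-benzyloxazolidin-2-one (LiCl, rt) to (S)-4-benzyl-3-[2-(4-allyl-2,6-dimethoxyphenoxy)acetyl]oxazolidin-2-one F3. The Z boron enolate (Bu2BOTf, iPr2NEt, CH2Cl2, −78 → 0 °C) should add to 5 through a chair transition state on the face away from the benzyl group, giving the syn adduct (S)-4-benzyl-3-[(2S,3R)-2-(4-allyl-2,6-dimethoxyphenoxy)-3-hydroxy-3-(3,4,5-trimethoxyphenyl)propanoyl]oxazolidin-2-one F4. LiBH4 (THF, MeOH, 0 °C) then releases the auxiliary and gives diol 13.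

2. Step 7. β-Elimination of the C8 aryloxide from the activated silicate, or protodesilylation at benzylic C7, may outrun the shift of C7 from silicon to oxygen. The fallback avoids a C–Si bond by asymmetric transfer hydrogenation with dynamic kinetic resolution; it sets out from 3 and comes back at 13. Commercial ethyl 3-oxo-3-(3,4,5-trimethoxyphenyl)propanoate is brominated (NBS, cat. NH4OAc, Et2O) to ethyl 2-bromo-3-oxo-3-(3,4,5-trimethoxyphenyl)propanoate F5. Displacement with 3 (K2CO3, acetone) gives ethyl 2-(4-allyl-2,6-dimethoxyphenoxy)-3-oxo-3-(3,4,5-trimethoxyphenyl)propanoate F6. Noyori-type transfer hydrogenation (RuCl[(S,S)-TsDPEN](p-cymene), HCO2H/Et3N, CH2Cl2, 30 °C) reduces the ketone while C8 epimerises; on α-alkoxy β-keto esters this gives syn α-alkoxy β-hydroxy esters. It should therefore give ethyl (2S,3R)-2-(4-allyl-2,6-dimethoxyphenoxy)-3-hydroxy-3-(3,4,5-trimethoxyphenyl)propanoate F7, the catalyst antipode being chosen by the usual aryl ketone model. LiBH4 (THF, 0 °C) reduces the ester to diol 13.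

3. Step 3. Geometric control may erode, with the isomer having aryl trans to the ester forming alongside; this cannot be corrected later and would end in the erythro series. The fallback fixes the geometry by chelation and cross-coupling instead of olefination; it sets out from 3 and comes back at 6. Phenol 3 is alkylated with ethyl bromoacetate (K2CO3, acetone) to ethyl 2-(4-allyl-2,6-dimethoxyphenoxy)acetate F8. Claisen formylation (NaH, HCO2Et, THF) gives the sodium enolate of ethyl 2-(4-allyl-2,6-dimethoxyphenoxy)-3-oxopropanoate F9 (not isolated), in which the O–Na–O chelate holds the enolate oxygen cis to the ester. Trapping with PhNTf2 should give ethyl (E)-2-(4-allyl-2,6-dimethoxyphenoxy)-3-(trifluoromethylsulfonyloxy)prop-2-enoate F10. Suzuki–Miyaura coupling with (3,4,5-trimethoxyphenyl)boronic acid (Pd(PPh3)4, K3PO4, dioxane, 60 °C) replaces the triflate with retention and gives ester 6.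

Further compounds
F1 | step 6 | 2-(4-allyl-2,6-dimethoxyphenoxy)acetic acid | C=CCc1cc(OC)c(OCC(=O)O)c(OC)c1
F2 | step 6 | 2-(4-allyl-2,6-dimethoxyphenoxy)acetic pivalic anhydride (not isolated) | C=CCc1cc(OC)c(OCC(=O)OC(=O)C(C)(C)C)c(OC)c1
F3 | step 6 | (S)-4-benzyl-3-[2-(4-allyl-2,6-dimethoxyphenoxy)acetyl]oxazolidin-2-one | C=CCc1cc(OC)c(OCC(=O)N2[C@@H](Cc3ccccc3)COC2=O)c(OC)c1
F4 | step 6 | (S)-4-benzyl-3-[(2S,3R)-2-(4-allyl-2,6-dimethoxyphenoxy)-3-hydroxy-3-(3,4,5-trimethoxyphenyl)propanoyl]oxazolidin-2-one | C=CCc1cc(OC)c(O[C@H](C(=O)N2[C@@H](Cc3ccccc3)COC2=O)[C@H](O)c4cc(OC)c(OC)c(OC)c4)c(OC)c1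
F5 | step 7 | ethyl 2-bromo-3-oxo-3-(3,4,5-trimethoxyphenyl)propanoate | CCOC(=O)C(Br)C(=O)c1cc(OC)c(OC)c(OC)c1
F6 | step 7 | ethyl 2-(4-allyl-2,6-dimethoxyphenoxy)-3-oxo-3-(3,4,5-trimethoxyphenyl)propanoate | C=CCc1cc(OC)c(OC(C(=O)OCC)C(=O)c2cc(OC)c(OC)c(OC)c2)c(OC)c1
F7 | step 7 | ethyl (2S,3R)-2-(4-allyl-2,6-dimethoxyphenoxy)-3-hydroxy-3-(3,4,5-trimethoxyphenyl)propanoate | C=CCc1cc(OC)c(O[C@H](C(=O)OCC)[C@H](O)c2cc(OC)c(OC)c(OC)c2)c(OC)c1
F8 | step 3 | ethyl 2-(4-allyl-2,6-dimethoxyphenoxy)acetate | C=CCc1cc(OC)c(OCC(=O)OCC)c(OC)c1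
F9 | step 3 | ethyl 2-(4-allyl-2,6-dimethoxyphenoxy)-3-oxopropanoate (as sodium enolate, not isolated) | C=CCc1cc(OC)c(OC(C=O)C(=O)OCC)c(OC)c1
F10 | step 3 | ethyl (E)-2-(4-allyl-2,6-dimethoxyphenoxy)-3-(trifluoromethylsulfonyloxy)prop-2-enoate | C=CCc1cc(OC)c(O/C(C(=O)OCC)=C/OS(=O)(=O)C(F)(F)F)c(OC)c1
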